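The route rests on cutting the trimethylcyclohexene ring into two three-carbon pieces. In that ring the methyl-bearing sp2 carbon and the gem-dimethyl carbon both flank the chain-bearing carbon, so they are the two α-carbons of a latent ketone, and the other three ring atoms are a plain CH2CH2CH2 unit. The key step joins ethyl isopropenyl ketone and 1-chloro-3-iodopropane in one pot (conjugate reduction, C-alkylation, cycloalkylation) to 2,2,6-trimethylcyclohexanone, forming both ring CH2–C bonds at once. Its enol triflate is then coupled with an alkylborane from a chromene diene, built from (S)-linalool by SNAr etherification, ring-closing metathesis and allylic oxidation.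

Key step: step 1

Remark 1: (S)-(+)-linalool 9 is taken as enantiomerically pure; its carbinol carbon becomes C2 of the chromene with the same descriptor, because the CIP order O > sp2 carbon > CH2 > CH3 holds throughout.
Remark 2: 2H-chromenes can racemise by reversible electrocyclic ring opening under irradiation or strong heating, so every step after the ring closure runs at or below 50 °C and away from strong light.

Step 1
Reactants: 1 2-methylpent-1-en-3-one; 2 1-chloro-3-iodopropane
Product: 5 racemic 2,2,6-trimethylcyclohexan-1-one, via potassium enolate 3 (not isolated), via chloro ketone 4 (not isolated)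
Conditions: KBH(s-Bu)3 (K-Selectride, 1.0 equiv), THF, −78 °C; then 2 (1.2 equiv), −78 °C → rt; then KN(SiMe3)2 (1.3 equiv), −78 → 50 °C
Reagents that add atoms: none
Why: Conjugate hydride addition of the trialkylborohydride to enone 1 should give the tetrasubstituted enolate 3 regiospecifically, and 3 is C-alkylated by the iodide end of 2 to set the gem-dimethyl quaternary carbon (first new ring bond, CMe2–CH2); chloro ketone 4 then has α-hydrogens only on its ethyl CH2, so the amide base gives a single enolate that closes the ring by intramolecular SN2 displacement of chloride (second new ring bond, CH(CH3)–CH2). The closest known reaction types are the reductive alkylation of enones with trialkylborohydrides and the α,α′-annulation of ketones with 1,3-dihalopropanes, a formal [3+3] ring synthesis. The one ring that closes does so in a 6-(enolendo)-exo-tet mode. The only new stereocentre, C6 of 5, forms racemic and is erased when it becomes sp2 in step 2, so no stereocontrol is needed. The step needs regiocontrol of both enolisations and C- over O-alkylation: hydride can only deliver the enolate at the isopropenyl carbon, the quaternised carbon then blocks that side, and O-alkylation of the last enolate would require an eight-membered ring.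

Step 2
Reactants: 5 racemic 2,2,6-trimethylcyclohexan-1-one
Product: 6 2,6,6-trimethylcyclohex-1-en-1-yl trifluoromethanesulfonate
Conditions: LiN(i-Pr)2 (LDA), THF, −78 → 0 °C; then PhNTf2, 0 °C → rt
Reagents that add atoms: N-phenylbis(trifluoromethanesulfonimide), O=S(=O)(N(c1ccccc1)S(=O)(=O)C(F)(F)F)C(F)(F)F
Why: The only α-hydrogen of 5 sits on C6, so LDA should give a single enolate, which is O-sulfonylated by PhNTf2 (enol triflate formation); this fixes the ring double bond between the methyl-bearing carbon and the future chain-bearing carbon and erases the C6 stereocentre.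

Step 3
Reactants: 7 2-fluoro-5-hydroxybenzaldehyde
Product: 8 2-fluoro-5-(methoxymethoxy)benzaldehyde
Conditions: MOMCl, i-Pr2NEt, CH2Cl2, 0 °C → rt
Reagents that add atoms: chloromethyl methyl ether (MOMCl), COCCl
Why: O-alkylation of the phenol with MOMCl and a hindered amine base (acetal protection) masks the acidic hydroxyl, which as its phenoxide would switch off the arene towards substitution in the next step.

Step 4
Reactants: 8 2-fluoro-5-(methoxymethoxy)benzaldehyde; 9 (S)-(+)-linalool
Product: 10 2-{[(3S)-3,7-dimethylocta-1,6-dien-3-yl]oxy}-5-(methoxymethoxy)benzaldehyde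
Conditions: 9 (1.1 equiv), KN(SiMe3)2 (1.0 equiv), THF, 0 °C; then 8, DMF, 0 °C → rt
Reagents that add atoms: none
Why: Nucleophilic aromatic substitution (SNAr through a Meisenheimer adduct) in which the preformed tertiary potassium alkoxide displaces the fluoride activated by the ortho formyl group; the carbinol C–O bond of 9 is never broken, so its S configuration passes unchanged into the ether.

Step 5
Reactants: 10 2-{[(3S)-3,7-dimethylocta-1,6-dien-3-yl]oxy}-5-(methoxymethoxy)benzaldehyde
Product: 11 1-{[(3S)-3,7-dimethylocta-1,6-dien-3-yl]oxy}-2-ethenyl-4-(methoxymethoxy)benzene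
Conditions: Ph3PCH3Br, KOt-Bu, THF, 0 °C → rt
Reagents that add atoms: methyltriphenylphosphonium bromide, C[P+](c1ccccc1)(c1ccccc1)c1ccccc1.[Br-]
Why: Wittig methylenation of the aryl aldehyde with the non-stabilised ylide should give the styrene needed for ring closure under cold, basic conditions that leave the tertiary allyl aryl ether intact.

Step 6
Reactants: 11 1-{[(3S)-3,7-dimethylocta-1,6-dien-3-yl]oxy}-2-ethenyl-4-(methoxymethoxy)benzene
Product: 12 (2S)-6-(methoxymethoxy)-2-methyl-2-(4-methylpent-3-en-1-yl)-2H-chromene
Conditions: RuCl2(=CHPh)(PCy3)2 (first-generation Grubbs catalyst, 5 mol%), CH2Cl2 (0.01 M), 40 °C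
Reagents that add atoms: none
Why: Ring-closing olefin metathesis between the styrene and the allylic vinyl group closes the six-membered pyran ring with loss of ethylene; the first-generation catalyst loads on the unhindered styrene and hardly touches the trisubstituted side-chain alkene, and the quaternary stereocentre is not involved.

Step 7
Reactants: 12 (2S)-6-(methoxymethoxy)-2-methyl-2-(4-methylpent-3-en-1-yl)-2H-chromene
Product: 14 (2E)-5-[(2S)-6-(methoxymethoxy)-2-methyl-2H-chromen-2-yl]-2-methylpent-2-enal, via allylic alcohol 13 (not isolated)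
Conditions: SeO2 (20 mol%), t-BuOOH (3 equiv), salicylic acid (cat.), CH2Cl2, rt; then MnO2, CH2Cl2, rt
Reagents that add atoms: tert-butyl hydroperoxide, CC(C)(C)OO; selenium dioxide, O=[Se]=O
Why: Selenium dioxide allylic oxidation (ene reaction followed by [2,3]-sigmatropic shift) attacks the methyl group trans to the chain on the more substituted alkene carbon, which sets the E geometry, and MnO2 takes the allylic alcohol on to the enal; C2 of the chromene carries no hydrogen, so the ring alkene has no allylic C–H to oxidise.

Step 8
Reactants: 14 (2E)-5-[(2S)-6-(methoxymethoxy)-2-methyl-2H-chromen-2-yl]-2-methylpent-2-enal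
Product: 15 (2S)-6-(methoxymethoxy)-2-methyl-2-[(3E)-4-methylhexa-3,5-dien-1-yl]-2H-chromene
Conditions: Ph3PCH3Br, KOt-Bu, THF, 0 °C
Reagents that add atoms: methyltriphenylphosphonium bromide, C[P+](c1ccccc1)(c1ccccc1)c1ccccc1.[Br-]
Why: Wittig methylenation of the enal adds the one carbon that becomes the CH2 next to the cyclohexene ring and should give the terminal diene without touching the E-trisubstituted alkene.

Step 9
Reactants: 15 (2S)-6-(methoxymethoxy)-2-methyl-2-[(3E)-4-methylhexa-3,5-dien-1-yl]-2H-chromene; 6 2,6,6-trimethylcyclohex-1-en-1-yl trifluoromethanesulfonate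
Product: 17 (2S)-6-(methoxymethoxy)-2-methyl-2-[(3E)-4-methyl-6-(2,6,6-trimethylcyclohex-1-en-1-yl)hex-3-en-1-yl]-2H-chromene, via alkylborane 16 (not isolated)
Conditions: 9-BBN (1.2 equiv), THF, 0 °C → rt; then 6, PdCl2(dppf) (10 mol%), AsPh3, aq. Cs2CO3, DMF, 50 °C
Reagents that add atoms: none
Why: 9-BBN places boron on the terminal carbon of the only monosubstituted alkene (anti-Markovnikov hydroboration), and the primary alkylborane then undergoes B-alkyl Suzuki–Miyaura coupling with enol triflate 6 (oxidative addition to zerovalent palladium, base-assisted transmetalation, reductive elimination), which joins the fragments and leaves the tetrasubstituted ring alkene where the triflate was.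

Step 10
Reactants: 17 (2S)-6-(methoxymethoxy)-2-methyl-2-[(3E)-4-methyl-6-(2,6,6-trimethylcyclohex-1-en-1-yl)hex-3-en-1-yl]-2H-chromene
Product: 18 (2S)-2-methyl-2-[(3E)-4-methyl-6-(2,6,6-trimethylcyclohex-1-en-1-yl)hex-3-en-1-yl]-2H-chromen-6-ol
Conditions: HCl (cat.), MeOH, rt
Reagents that add atoms: none
Why: Acid-catalysed transacetalisation in methanol cleaves the MOM ether to the free phenol under conditions that should be mild enough for the chromene, the E-trisubstituted alkene and the tetrasubstituted ring alkene.

Compound list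
1 | 2-methylpent-1-en-3-one (ethyl isopropenyl ketone) | C=C(C)C(=O)CC | starting material
2 | 1-chloro-3-iodopropane | ClCCCI | starting material
3 | potassium 2-methylpent-2-en-3-olate | CCC([O-])=C(C)C.[K+] | intermediate
4 | 7-chloro-4,4-dimethylheptan-3-one | CCC(=O)C(C)(C)CCCCl | intermediate
5 | 2,2,6-trimethylcyclohexan-1-one (racemic) | CC1CCCC(C)(C)C1=O | intermediate
6 | 2,6,6-trimethylcyclohex-1-en-1-yl trifluoromethanesulfonate | CC1=C(OS(=O)(=O)C(F)(F)F)C(C)(C)CCC1 | intermediate
7 | 2-fluoro-5-hydroxybenzaldehyde | O=Cc1cc(O)ccc1F | starting material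
8 | 2-fluoro-5-(methoxymethoxy)benzaldehyde | O=Cc1cc(OCOC)ccc1F | intermediate
9 | (S)-(+)-linalool, (3S)-3,7-dimethylocta-1,6-dien-3-ol | CC(C)=CCC[C@@](C)(C=C)O | starting material
10 | 2-{[(3S)-3,7-dimethylocta-1,6-dien-3-yl]oxy}-5-(methoxymethoxy)benzaldehyde | CC(C)=CCC[C@@](C)(C=C)Oc1ccc(OCOC)cc1C=O | intermediate
11 | 1-{[(3S)-3,7-dimethylocta-1,6-dien-3-yl]oxy}-2-ethenyl-4-(methoxymethoxy)benzene | CC(C)=CCC[C@@](C)(C=C)Oc1ccc(OCOC)cc1C=C | intermediate
12 | (2S)-6-(methoxymethoxy)-2-methyl-2-(4-methylpent-3-en-1-yl)-2H-chromene | CC(C)=CCC[C@@]1(C)C=Cc2cc(OCOC)ccc2O1 | intermediate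
13 | (2E)-5-[(2S)-6-(methoxymethoxy)-2-methyl-2H-chromen-2-yl]-2-methylpent-2-en-1-ol | OC/C(C)=C/CC[C@@]1(C)C=Cc2cc(OCOC)ccc2O1 | intermediate
14 | (2E)-5-[(2S)-6-(methoxymethoxy)-2-methyl-2H-chromen-2-yl]-2-methylpent-2-enal | O=C/C(C)=C/CC[C@@]1(C)C=Cc2cc(OCOC)ccc2O1 | intermediate
15 | (2S)-6-(methoxymethoxy)-2-methyl-2-[(3E)-4-methylhexa-3,5-dien-1-yl]-2H-chromene | C=C/C(C)=C/CC[C@@]1(C)C=Cc2cc(OCOC)ccc2O1 | intermediate
16 | 9-{(3E)-6-[(2S)-6-(methoxymethoxy)-2-methyl-2H-chromen-2-yl]-3-methylhex-3-en-1-yl}-9-borabicyclo[3.3.1]nonane | C1CCC2CCCC1B2CC/C(C)=C/CC[C@@]3(C)C=Cc4cc(OCOC)ccc4O3 | intermediate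
17 | (2S)-6-(methoxymethoxy)-2-methyl-2-[(3E)-4-methyl-6-(2,6,6-trimethylcyclohex-1-en-1-yl)hex-3-en-1-yl]-2H-chromene | CC1=C(CC/C(C)=C/CC[C@@]2(C)C=Cc3cc(OCOC)ccc3O2)C(C)(C)CCC1 | intermediate
18 | (2S)-2-methyl-2-[(3E)-4-methyl-6-(2,6,6-trimethylcyclohex-1-en-1-yl)hex-3-en-1-yl]-2H-chromen-6-ol | CC1=C(CC/C(C)=C/CC[C@@]2(C)C=Cc3cc(O)ccc3O2)C(C)(C)CCC1 | target

Total step count: 10. Longest linear sequence: 8 steps (steps 3 to 10); the ring branch (steps 1 and 2) joins at step 9.

Steps most likely to fail

Step 1. The hindered, borane-associated tetrasubstituted enolate may alkylate slowly, so that proton transfer from the chloro ketone to unreacted enolate, polyalkylation or incomplete ring closure onto the chloride erode the yield. The fallback keeps the same two ring bonds formed in one operation but makes the second by acylation instead of alkylation. It sets out from 1, which is hydrogenated (H2, palladium on carbon, EtOAc) to 2-methylpentan-3-one F1. F1 and methyl acrylate with KOt-Bu in THF/t-BuOH should undergo thermodynamic Michael addition at the isopropyl carbon followed by intramolecular Claisen condensation of the ethyl CH2 onto the ester, giving 2,4,4-trimethylcyclohexane-1,3-dione F2. Oxalyl chloride with catalytic DMF in CH2Cl2 converts the less hindered carbonyl into the vinyl chloride 3-chloro-2,6,6-trimethylcyclohex-2-en-1-one F3. Hydrogenation (H2, palladium on carbon, Et3N, EtOAc) removes the chlorine and saturates the alkene, and the route is rejoined at 5.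

Step 9. Oxidative addition and transmetalation at the enol triflate, which is flanked by a quaternary carbon and a methyl-bearing carbon, may be slow, so that protodeboronation, β-hydride elimination or triflate hydrolysis take over. The fallback replaces the cross-coupling by carbonyl addition and dehydration and sets out from 15 and ketone 5. Hydroboration of 15 with 9-BBN and oxidation (NaOH, H2O2) gives (3E)-6-[(2S)-6-(methoxymethoxy)-2-methyl-2H-chromen-2-yl]-3-methylhex-3-en-1-ol F4. Appel-type iodination (I2, PPh3, imidazole, CH2Cl2) gives (2S)-2-[(3E)-6-iodo-4-methylhex-3-en-1-yl]-6-(methoxymethoxy)-2-methyl-2H-chromene F5. Iodine–lithium exchange (t-BuLi, Et2O, −78 °C), transmetalation with CeCl3 and addition to 5 gives 1-{(3E)-6-[(2S)-6-(methoxymethoxy)-2-methyl-2H-chromen-2-yl]-3-methylhex-3-en-1-yl}-2,2,6-trimethylcyclohexan-1-ol F6 as a diastereomer mixture. Dehydration towards the ring methine (SOCl2, pyridine, 0 °C, or Burgess reagent) should give the tetrasubstituted alkene, and the route is rejoined at 17.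

Step 4. The alkoxide may add reversibly to the formyl group and trigger hydride-transfer side reactions, or substitution may stall because the para alkoxy group deactivates the ring. The fallback moves the activation to a cyano group, which cannot be attacked in this way, and unveils the aldehyde afterwards; it sets out from 9. The potassium alkoxide of 9 (KN(SiMe3)2, THF/DMF) is arylated with 2-fluoro-5-(methoxymethoxy)benzonitrile F7, made from commercial 2-fluoro-5-hydroxybenzonitrile and MOMCl. This gives 2-{[(3S)-3,7-dimethylocta-1,6-dien-3-yl]oxy}-5-(methoxymethoxy)benzonitrile F8. Partial reduction with i-Bu2AlH (toluene, −78 °C) and mild hydrolysis of the aluminium imine gives the aldehyde, and the route is rejoined at 10.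

Further compounds
F1 | step 1 | 2-methylpentan-3-one | CCC(=O)C(C)C
F2 | step 1 | 2,4,4-trimethylcyclohexane-1,3-dione | CC1C(=O)CCC(C)(C)C1=O
F3 | step 1 | 3-chloro-2,6,6-trimethylcyclohex-2-en-1-one | CC1=C(Cl)CCC(C)(C)C1=O
F4 | step 9 | (3E)-6-[(2S)-6-(methoxymethoxy)-2-methyl-2H-chromen-2-yl]-3-methylhex-3-en-1-ol | OCC/C(C)=C/CC[C@@]1(C)C=Cc2cc(OCOC)ccc2O1
F5 | step 9 | (2S)-2-[(3E)-6-iodo-4-methylhex-3-en-1-yl]-6-(methoxymethoxy)-2-methyl-2H-chromene | ICC/C(C)=C/CC[C@@]1(C)C=Cc2cc(OCOC)ccc2O1
F6 | step 9 | 1-{(3E)-6-[(2S)-6-(methoxymethoxy)-2-methyl-2H-chromen-2-yl]-3-methylhex-3-en-1-yl}-2,2,6-trimethylcyclohexan-1-ol | CC1CCCC(C)(C)C1(O)CC/C(C)=C/CC[C@@]2(C)C=Cc3cc(OCOC)ccc3O2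
F7 | step 4 | 2-fluoro-5-(methoxymethoxy)benzonitrile | N#Cc1cc(OCOC)ccc1F
F8 | step 4 | 2-{[(3S)-3,7-dimethylocta-1,6-dien-3-yl]oxy}-5-(methoxymethoxy)benzonitrile | CC(C)=CCC[C@@](C)(C=C)Oc1ccc(OCOC)cc1C#N
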